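**Plan**

1. Ring A (the butenolide: O1, C2(=O), C3, C4, C5) is cut at C2–C3. The O1–C2 bond is kept as an aryl enol carbonate on the C5 oxygen, and C3 becomes a cis vinyl iodide.
2. This is possible because ring A is an enol lactone: O1 sits on sp2 carbon C5 of the exocyclic C5=C1' bond, so O1–C2 can be made first by O-acylation of a C5 ketone enolate, and the cis C3=C4 bond holds C3 beside C2.
3. Further cuts, in order: C3–I/C4–H (hydroiodination of a C3≡C4 ynone), C4–C5 (alkynyllithium plus Weinreb amide), C4'=C5' (Julia–Kocienski), C6'=C7' (Wittig), and the two C–C bonds at ring B (3,4-disubstituted furan).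
4. Forward: rings B and C are bought as furans and joined through the CH2 bridge; fragment 1 (bis-furan enal 11) and fragment 2 (sulfone 18) are joined at C4'=C5'; the ynone is added; ring A is closed last.
5. Stereochemistry: C2' (S) comes from (R)-monomethyl 3-methylglutarate, whose two ends are exchanged in role without touching the centre. 6'E comes from the stabilised Wittig, 4'E from the Julia–Kocienski step, cis C3=C4 from anti-hydroiodination, and 5Z from the Z(O)-enolate trapped as carbonate.

Key step: step 14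

Remark: compounds 1, 2, 6, 10, 12, 16, 21 and 25 are taken as catalogue compounds; 12 is used as the (R)-enantiomer.

**Route**

Step 1
Reactants: 1 3,4-dibromofuran; 2 furan-3-carbaldehyde
Product: 4 (4-bromofuran-3-yl)(furan-3-yl)methanol (racemic), via (4-bromofuran-3-yl)lithium 3 (not isolated)
Conditions: n-BuLi (1.0 equiv), Et2O, –78 °C; then 2, –78 °C; H2O
Reagents that add atoms: none
Why: Bromine–lithium exchange on one of the two equivalent C–Br bonds followed by 1,2-addition of the 3-furyllithium to the aldehyde (organolithium addition) should work because the 3-lithiofuran is stable at –78 °C, and the carbinol centre is formed racemic on purpose since step 2 reduces it to CH2.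

Step 2
Reactants: 4 (4-bromofuran-3-yl)(furan-3-yl)methanol
Product: 5 3-bromo-4-(furan-3-ylmethyl)furan
Conditions: Et3SiH, CF3CO2H, CH2Cl2, –40 to 0 °C
Reagents that add atoms: none
Why: Ionic hydrogenation should work because the carbinol ionises easily to a cation stabilised by two 3-furyl groups, which Et3SiH traps as CH2 at a temperature low enough to spare the furan rings and the C–Br bond.

Step 3
Reactants: 5 3-bromo-4-(furan-3-ylmethyl)furan; 6 oxetane
Product: 8 3-[4-(furan-3-ylmethyl)furan-3-yl]propan-1-ol, via [4-(furan-3-ylmethyl)furan-3-yl]lithium 7 (not isolated)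
Conditions: n-BuLi, THF, –78 °C; then 6, BF3·OEt2, –78 °C; H2O
Reagents that add atoms: none
Why: A second bromine–lithium exchange followed by BF3-assisted SN2 ring opening of oxetane by the aryllithium installs the three-carbon arm as a primary alcohol, exchange at –78 °C being faster than deprotonation of any furan or bridge C–H.

Step 4
Reactants: 8 3-[4-(furan-3-ylmethyl)furan-3-yl]propan-1-ol
Product: 9 3-[4-(furan-3-ylmethyl)furan-3-yl]propanal
Conditions: Dess–Martin periodinane, CH2Cl2, 0 °C to rt
Reagents that add atoms: none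
Why: Dess–Martin oxidation takes the primary alcohol to the aldehyde under near-neutral conditions that both furans tolerate.

Step 5
Reactants: 9 3-[4-(furan-3-ylmethyl)furan-3-yl]propanal; 10 2-(triphenylphosphoranylidene)propanal
Product: 11 (2E)-5-[4-(furan-3-ylmethyl)furan-3-yl]-2-methylpent-2-enal
Conditions: toluene, 80 °C
Reagents that add atoms: none
Why: Wittig olefination with a stabilised ylide should give the (E)-2-methyl-2-enal (formyl group trans to the chain), which fixes the future 6'E geometry.

Step 6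
Reactants: 12 (3R)-5-methoxy-3-methyl-5-oxopentanoic acid
Product: 14 (4S)-4-methyloxan-2-one, via hydroxy acid 13 (not isolated)
Conditions: LiBH4, THF, 0 °C to rt; then 2 M HCl, rt
Reagents that add atoms: none
Why: Chemoselective ester reduction followed by lactonisation should work because LiBH4 reduces the methyl ester but not the lithium carboxylate, so the former acid carbon becomes the lactone carbonyl while the stereocentre is untouched (its descriptor changes from R to S only through the priority rules).

Step 7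
Reactants: 14 (4S)-4-methyloxan-2-one
Product: 15 (3S)-5-hydroxy-N-methoxy-N,3-dimethylpentanamide
Conditions: MeNH(OMe)·HCl, AlMe3, CH2Cl2, 0 °C to rt; then H2O
Reagents that add atoms: N,O-dimethylhydroxylamine hydrochloride, CNOC.Cl
Why: Weinreb aminolysis of the lactone by the aluminium amide opens the ring to the hydroxy Weinreb amide, which is used at once to avoid relactonisation.

Step 8
Reactants: 15 (3S)-5-hydroxy-N-methoxy-N,3-dimethylpentanamide; 16 1-phenyl-1H-tetrazole-5-thiol
Product: 17 (3R)-N-methoxy-N,3-dimethyl-5-[(1-phenyl-1H-tetrazol-5-yl)sulfanyl]pentanamide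
Conditions: PPh3, DIAD, THF, 0 °C to rt
Reagents that add atoms: none
Why: Mitsunobu thioetherification of the primary alcohol with the acidic heteroaryl thiol is a standard entry to Julia–Kocienski sulfones, and the descriptor change to R is formal only (sulfur raises the priority of that branch).

Step 9
Reactants: 17 (3R)-N-methoxy-N,3-dimethyl-5-[(1-phenyl-1H-tetrazol-5-yl)sulfanyl]pentanamide
Product: 18 (3R)-N-methoxy-N,3-dimethyl-5-[(1-phenyl-1H-tetrazol-5-yl)sulfonyl]pentanamide
Conditions: (NH4)6Mo7O24·4H2O (cat.), 30% H2O2, EtOH, 0 °C to rt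
Reagents that add atoms: hydrogen peroxide, OO
Why: Molybdate-catalysed peroxide oxidation converts the sulfide to the sulfone and leaves the Weinreb amide alone.

Step 10
Reactants: 18 (3R)-N-methoxy-N,3-dimethyl-5-[(1-phenyl-1H-tetrazol-5-yl)sulfonyl]pentanamide; 11 (2E)-5-[4-(furan-3-ylmethyl)furan-3-yl]-2-methylpent-2-enal
Product: 20 (3S,5E,7E)-10-[4-(furan-3-ylmethyl)furan-3-yl]-N-methoxy-N,3,7-trimethyldeca-5,7-dienamide, via potassium sulfonyl carbanion 19 (not isolated)
Conditions: KN(SiMe3)2, DME, –60 °C; then 11, –60 °C to rt; H2O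
Reagents that add atoms: none
Why: Julia–Kocienski olefination should join the fragments with the new disubstituted alkene E, because the sulfone α-CH is far more acidic than the amide α-CH and the enal cannot enolise at its α-carbon.

Step 11
Reactants: 20 (3S,5E,7E)-10-[4-(furan-3-ylmethyl)furan-3-yl]-N-methoxy-N,3,7-trimethyldeca-5,7-dienamide; 21 tert-butyldimethyl(prop-2-yn-1-yloxy)silane
Product: 23 (6S,8E,10E)-1-[(tert-butyldimethylsilyl)oxy]-13-[4-(furan-3-ylmethyl)furan-3-yl]-6,10-dimethyltrideca-8,10-dien-2-yn-4-one, via lithium acetylide 22 (not isolated)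
Conditions: n-BuLi, THF, –78 °C (21 to 22); then 20, –78 to –20 °C; poured into cold 1 M HCl
Reagents that add atoms: none
Why: Weinreb ketone synthesis should stop at the ynone because the chelated tetrahedral adduct survives until the acidic quench, which also protonates the released amine before it can add to the ynone.

Step 12
Reactants: 23 (6S,8E,10E)-1-[(tert-butyldimethylsilyl)oxy]-13-[4-(furan-3-ylmethyl)furan-3-yl]-6,10-dimethyltrideca-8,10-dien-2-yn-4-one
Product: 24 (2Z,6S,8E,10E)-1-[(tert-butyldimethylsilyl)oxy]-13-[4-(furan-3-ylmethyl)furan-3-yl]-2-iodo-6,10-dimethyltrideca-2,8,10-trien-4-one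
Conditions: NaI, AcOH, MeCN, rt, dark
Reagents that add atoms: sodium iodide, [Na+].[I-]
Why: Conjugate hydroiodination of the ynone places iodide on the β-carbon and protonates the iodoallenol anti to iodine, so iodine and the acyl group end up cis (the future cis C3=C4 bond of ring A) under conditions mild enough for the furans, the diene and the silyl ether.

Step 13
Reactants: 24 (2Z,6S,8E,10E)-1-[(tert-butyldimethylsilyl)oxy]-13-[4-(furan-3-ylmethyl)furan-3-yl]-2-iodo-6,10-dimethyltrideca-2,8,10-trien-4-one; 25 2,4,6-trichlorophenyl chloroformate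
Product: 27 (2Z,4Z,6S,8E,10E)-1-[(tert-butyldimethylsilyl)oxy]-13-[4-(furan-3-ylmethyl)furan-3-yl]-2-iodo-6,10-dimethyltrideca-2,4,8,10-tetraen-4-yl 2,4,6-trichlorophenyl carbonate, via potassium dienolate 26 (not isolated)
Conditions: KN(SiMe3)2, THF, –78 °C; then 25, –78 to –40 °C
Reagents that add atoms: none
Why: Kinetic deprotonation at the saturated α'-CH2 should give the cross-conjugated Z(O)-dienolate (the alkenyl acyl group disfavours the E(O) geometry by allylic strain), and the hard chloroformate acylates the potassium enolate on oxygen (enol carbonate formation), which lays down the O1–C2 bond and fixes the future C5=C1' geometry as Z.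

Step 14
Reactants: 27 (2Z,4Z,6S,8E,10E)-1-[(tert-butyldimethylsilyl)oxy]-13-[4-(furan-3-ylmethyl)furan-3-yl]-2-iodo-6,10-dimethyltrideca-2,4,8,10-tetraen-4-yl 2,4,6-trichlorophenyl carbonate
Product: 30 (5Z)-3-{[(tert-butyldimethylsilyl)oxy]methyl}-5-[(2S,4E,6E)-9-[4-(furan-3-ylmethyl)furan-3-yl]-2,6-dimethylnona-4,6-dien-1-ylidene]furan-2(5H)-one, via alkenyllithium 28 (not isolated), via cyclic lithium alkoxide 29 (not isolated)
Conditions: n-BuLi (1.05 equiv), THF/Et2O/pentane, –100 °C; then AcOH, –100 °C to rt
Reagents that add atoms: none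
Why: Iodine–lithium exchange at C3 is far faster at –100 °C than addition of n-BuLi to the hindered aryl carbonate, and alkenyllithium 28 keeps its cis geometry, so the carbanion at C3 lies next to the carbonate carbon C2 (the s-trans diene conformer puts O1 syn to C3). Attack of C3 on C2 closes ring A in the 5-exo-trig mode to the tetrahedral alkoxide 29, which expels 2,4,6-trichlorophenoxide, a much better leaving group than the dienolate oxygen O1, so the O1–C2 bond stays and the lactone results. The closest known reaction type is the Parham cyclization (halogen–lithium exchange followed by intramolecular acyl substitution), related also to the anionic homo-Fries O-to-C carbonyl transfer. No stereocentre is formed; the 5Z geometry of C5=C1' and the cis C3=C4 bond are carried over from 27, and C2' is remote from every basic site. The step needs chemoselectivity for exchange over carbonyl addition and over loss of the allylic silyloxy group from 28, which the iodide, the low temperature and the immediate intramolecular trapping should secure.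

Step 15
Reactants: 30 (5Z)-3-{[(tert-butyldimethylsilyl)oxy]methyl}-5-[(2S,4E,6E)-9-[4-(furan-3-ylmethyl)furan-3-yl]-2,6-dimethylnona-4,6-dien-1-ylidene]furan-2(5H)-one
Product: 31 (5Z)-5-[(2S,4E,6E)-9-[4-(furan-3-ylmethyl)furan-3-yl]-2,6-dimethylnona-4,6-dien-1-ylidene]-3-(hydroxymethyl)furan-2(5H)-one
Conditions: HF·pyridine, pyridine, THF, 0 °C
Reagents that add atoms: none
Why: Fluoride-mediated silyl ether cleavage under buffered, non-basic conditions should free the primary alcohol without touching the alkylidene butenolide or the furans.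

**Compound list**

1 | 3,4-dibromofuran | Brc1cocc1Br | starting material
2 | furan-3-carbaldehyde | O=Cc1ccoc1 | starting material
3 | (4-bromofuran-3-yl)lithium | [Li]c1cocc1Br | intermediate
4 | (4-bromofuran-3-yl)(furan-3-yl)methanol (racemic) | OC(c1cocc1Br)c1ccoc1 | intermediate
5 | 3-bromo-4-(furan-3-ylmethyl)furan | Brc1cocc1Cc1ccoc1 | intermediate
6 | oxetane | C1COC1 | starting material
7 | [4-(furan-3-ylmethyl)furan-3-yl]lithium | [Li]c1cocc1Cc1ccoc1 | intermediate
8 | 3-[4-(furan-3-ylmethyl)furan-3-yl]propan-1-ol | OCCCc1cocc1Cc1ccoc1 | intermediate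
9 | 3-[4-(furan-3-ylmethyl)furan-3-yl]propanal | O=CCCc1cocc1Cc1ccoc1 | intermediate
10 | 2-(triphenylphosphoranylidene)propanal | CC(C=O)=P(c1ccccc1)(c1ccccc1)c1ccccc1 | starting material
11 | (2E)-5-[4-(furan-3-ylmethyl)furan-3-yl]-2-methylpent-2-enal | O=C/C(C)=C/CCc1cocc1Cc1ccoc1 | intermediate
12 | (3R)-5-methoxy-3-methyl-5-oxopentanoic acid, the (R)-monomethyl ester of 3-methylglutaric acid | COC(=O)C[C@H](C)CC(=O)O | starting material
13 | (3S)-5-hydroxy-3-methylpentanoic acid | OCC[C@H](C)CC(=O)O | intermediate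
14 | (4S)-4-methyloxan-2-one | O=C1C[C@@H](C)CCO1 | intermediate
15 | (3S)-5-hydroxy-N-methoxy-N,3-dimethylpentanamide | CON(C)C(=O)C[C@@H](C)CCO | intermediate
16 | 1-phenyl-1H-tetrazole-5-thiol | Sc1nnnn1-c1ccccc1 | starting material
17 | (3R)-N-methoxy-N,3-dimethyl-5-[(1-phenyl-1H-tetrazol-5-yl)sulfanyl]pentanamide | CON(C)C(=O)C[C@@H](C)CCSc1nnnn1-c1ccccc1 | intermediate
18 | (3R)-N-methoxy-N,3-dimethyl-5-[(1-phenyl-1H-tetrazol-5-yl)sulfonyl]pentanamide | CON(C)C(=O)C[C@@H](C)CCS(=O)(=O)c1nnnn1-c1ccccc1 | intermediate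
19 | potassium salt of 18 deprotonated at C5 (the carbon next to sulfur) | CON(C)C(=O)C[C@@H](C)CC([K])S(=O)(=O)c1nnnn1-c1ccccc1 | intermediate
20 | (3S,5E,7E)-10-[4-(furan-3-ylmethyl)furan-3-yl]-N-methoxy-N,3,7-trimethyldeca-5,7-dienamide | CON(C)C(=O)C[C@@H](C)C/C=C/C(C)=C/CCc1cocc1Cc1ccoc1 | intermediate
21 | tert-butyldimethyl(prop-2-yn-1-yloxy)silane | C#CCO[Si](C)(C)C(C)(C)C | starting material
22 | {3-[(tert-butyldimethylsilyl)oxy]prop-1-yn-1-yl}lithium | [Li]C#CCO[Si](C)(C)C(C)(C)C | intermediate
23 | (6S,8E,10E)-1-[(tert-butyldimethylsilyl)oxy]-13-[4-(furan-3-ylmethyl)furan-3-yl]-6,10-dimethyltrideca-8,10-dien-2-yn-4-one | CC(C)(C)[Si](C)(C)OCC#CC(=O)C[C@@H](C)C/C=C/C(C)=C/CCc1cocc1Cc1ccoc1 | intermediate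
24 | (2Z,6S,8E,10E)-1-[(tert-butyldimethylsilyl)oxy]-13-[4-(furan-3-ylmethyl)furan-3-yl]-2-iodo-6,10-dimethyltrideca-2,8,10-trien-4-one (iodine cis to the ketone carbon) | CC(C)(C)[Si](C)(C)OC/C(I)=C/C(=O)C[C@@H](C)C/C=C/C(C)=C/CCc1cocc1Cc1ccoc1 | intermediate
25 | 2,4,6-trichlorophenyl chloroformate | O=C(Cl)Oc1c(Cl)cc(Cl)cc1Cl | starting material
26 | potassium (2Z,4Z,6S,8E,10E)-1-[(tert-butyldimethylsilyl)oxy]-13-[4-(furan-3-ylmethyl)furan-3-yl]-2-iodo-6,10-dimethyltrideca-2,4,8,10-tetraen-4-olate | CC(C)(C)[Si](C)(C)OC/C(I)=C/C(O[K])=C/[C@@H](C)C/C=C/C(C)=C/CCc1cocc1Cc1ccoc1 | intermediate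
27 | (2Z,4Z,6S,8E,10E)-1-[(tert-butyldimethylsilyl)oxy]-13-[4-(furan-3-ylmethyl)furan-3-yl]-2-iodo-6,10-dimethyltrideca-2,4,8,10-tetraen-4-yl 2,4,6-trichlorophenyl carbonate | CC(C)(C)[Si](C)(C)OC/C(I)=C/C(OC(=O)Oc1c(Cl)cc(Cl)cc1Cl)=C/[C@@H](C)C/C=C/C(C)=C/CCc1cocc1Cc1ccoc1 | intermediate
28 | alkenyllithium: 27 with lithium in place of iodine at C2, same geometry (formally 2E) | CC(C)(C)[Si](C)(C)OC/C([Li])=C/C(OC(=O)Oc1c(Cl)cc(Cl)cc1Cl)=C/[C@@H](C)C/C=C/C(C)=C/CCc1cocc1Cc1ccoc1 | intermediate
29 | lithium (5Z)-3-{[(tert-butyldimethylsilyl)oxy]methyl}-5-[(2S,4E,6E)-9-[4-(furan-3-ylmethyl)furan-3-yl]-2,6-dimethylnona-4,6-dien-1-ylidene]-2-(2,4,6-trichlorophenoxy)-2,5-dihydrofuran-2-olate (both C2 epimers) | CC(/C=C/C[C@H](C)/C=C1/C=C(CO[Si](C)(C)C(C)(C)C)C(O[Li])(Oc2c(Cl)cc(Cl)cc2Cl)O1)=C\CCc1cocc1Cc1ccoc1 | intermediate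
30 | (5Z)-3-{[(tert-butyldimethylsilyl)oxy]methyl}-5-[(2S,4E,6E)-9-[4-(furan-3-ylmethyl)furan-3-yl]-2,6-dimethylnona-4,6-dien-1-ylidene]furan-2(5H)-one | CC(/C=C/C[C@H](C)/C=C1/C=C(CO[Si](C)(C)C(C)(C)C)C(=O)O1)=C\CCc1cocc1Cc1ccoc1 | intermediate
31 | (5Z)-5-[(2S,4E,6E)-9-[4-(furan-3-ylmethyl)furan-3-yl]-2,6-dimethylnona-4,6-dien-1-ylidene]-3-(hydroxymethyl)furan-2(5H)-one | CC(/C=C/C[C@H](C)/C=C1/C=C(CO)C(=O)O1)=C\CCc1cocc1Cc1ccoc1 | target

**Totals and risks**

Total step count: 15
Longest linear sequence: 11 steps (steps 1 to 5 and 10 to 15)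

Steps most likely to fail:

Step 14. What may go wrong is addition of n-BuLi to the carbonate carbonyl, or loss of lithium silanolate from the alkenyllithium, before the ring closes. The fallback sets out from iodoenone 24 and leaves out steps 13 and 14. Carbonylation with PdCl2(PPh3)2, CO (1 atm) and NEt3 in MeCN at 50 °C should give 30 directly, where the route is rejoined: zerovalent palladium inserts into the C3–I bond, CO inserts, and the enol oxygen of the C5 ketone acylates the acylpalladium. This is the known carbonylative lactonisation of cis β-iodoenones to (Z)-alkylidene butenolides; no new compound is made on this path (F0).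

Step 13. What may go wrong is deprotonation at the silyloxy-bearing CH2 instead of the α'-CH2, loss of HI back to the ynone, C-acylation, or formation of an E/Z mixture at the new enol double bond. The fallback sets out from 24 and returns at 27. Soft enolisation with Me3SiOTf and NEt3 (CH2Cl2, –78 to 0 °C) gives, under equilibrating conditions, the trimethylsilyl dienol ether of 24, tert-butyl({(2Z,4Z,6S,8E,10E)-13-[4-(furan-3-ylmethyl)furan-3-yl]-2-iodo-6,10-dimethyl-4-[(trimethylsilyl)oxy]trideca-2,4,8,10-tetraen-1-yl}oxy)dimethylsilane F1, whose geometry can be checked and purified. Cleavage of F1 with t-BuOK (THF, –40 °C) then gives enolate 26 free of amine base, and 25 converts it to 27.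

Step 2. What may go wrong is acid-induced oligomerisation of the furan rings, or hydride delivery to a ring carbon of the delocalised cation. The fallback sets out from 1 and returns at 5, avoiding carbinol 4 and all acid. Compound 3 is generated as in step 1 and transmetalated with ZnCl2 to (4-bromofuran-3-yl)zinc chloride F2. Negishi coupling of F2 with commercial 3-(bromomethyl)furan (BrCc1ccoc1; Pd(PPh3)4, THF, rt) should give 5, since oxidative addition at the benzylic-type C–Br bond is faster than at the furyl C–Br bond.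

Further compounds
F0 | step 14 | none | none
F1 | step 13 | tert-butyl({(2Z,4Z,6S,8E,10E)-13-[4-(furan-3-ylmethyl)furan-3-yl]-2-iodo-6,10-dimethyl-4-[(trimethylsilyl)oxy]trideca-2,4,8,10-tetraen-1-yl}oxy)dimethylsilane | CC(C)(C)[Si](C)(C)OC/C(I)=C/C(O[Si](C)(C)C)=C/[C@@H](C)C/C=C/C(C)=C/CCc1cocc1Cc1ccoc1
F2 | step 2 | (4-bromofuran-3-yl)zinc chloride | Cl[Zn]c1cocc1Br
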